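**Retrosynthetic overview**

1. Decalin half: (+)-sclareolide 1 brings rings A and B, all four ring stereocentres and the tertiary C2–O bond. Reduction to lactol 2 and one-carbon homologation through enol ether 3 give lactol 4, a latent C3′ aldehyde.
2. Cyclohexane half: dihydro-β-ionone 5 brings ring C. A proposed enantioselective contra-thermodynamic alkene transposition sets C1″ in (S)-γ-dihydroionone 6, whose hydrazone 7 is the source of alkenyllithium 8.
3. C3′–C4′ disconnection: 8 adds to lithium lactolate 9 (from 4) to give the secondary allylic alcohol 10.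
4. Key disconnection, C–O: the C3′ oxygen of 10 is moved to the methylidene carbon by a [3,3] shift of its perrhenate ester, trapped as silyl ether 11. This makes the CH2–O bond and the E-alkene of target 12.
5. Ring order: no carbocycle is built; rings A and B come with 1 and ring C with 5 (only the lactol rings of 2 and 4 are formed and reopened).

Assumption: the enantiomer of the bis(oxazoline) ligand that gives (S)-6 in step 3 is fixed by a first small run, since the sense of induction of a new reaction cannot be predicted. Locants follow the systematic name of the target: decalin C1/C2/C4a/C8a, side chain C1′–C6′, cyclohexane C1″.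

**Route**

Step 1
Reactants: 1 (+)-sclareolide, (3aR,5aS,9aS,9bR)-3a,6,6,9a-tetramethyldecahydronaphtho[2,1-b]furan-2(1H)-one
Product: 2 sclareolide lactol (3aR,5aS,9aS,9bR)-3a,6,6,9a-tetramethyldodecahydronaphtho[2,1-b]furan-2-ol (anomer mixture)
Conditions: i-Bu2AlH (1.2 equiv), CH2Cl2, −78 °C; then aq. KNaC4H4O6
Reagents that add atoms: none
Why: DIBAL-H partial reduction of a lactone stops at the aluminium hemiacetal at −78 °C and gives the lactol on work-up; the ring stereocentres are untouched and the new anomeric centre is destroyed in step 2.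

Step 2
Reactants: 2 sclareolide lactol
Product: 4 six-membered lactol (4aR,6aS,10aS,10bR)-4a,7,7,10a-tetramethyldodecahydro-1H-benzo[f]chromen-3-ol (anomer mixture), via hydroxy enol ether 3 (not isolated)
Conditions: MeOCH2PPh3Cl (3.0 equiv), KN(SiMe3)2 (2.9 equiv), THF, 0 °C → rt; then 1 M aq. HCl, THF, rt
Reagents that add atoms: (methoxymethyl)triphenylphosphonium chloride, COC[P+](c1ccccc1)(c1ccccc1)c1ccccc1.[Cl-]; water, O
Why: Wittig olefination of the ring-opened hydroxy-aldehyde tautomer with the methoxymethylene ylide, then enol-ether hydrolysis, is the standard one-carbon aldehyde homologation; the freed C3′ aldehyde is captured by the tertiary C2 hydroxyl as the lactol and no decalin stereocentre is affected.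

Step 3
Reactants: 5 dihydro-β-ionone, 4-(2,6,6-trimethylcyclohex-1-en-1-yl)butan-2-one
Product: 6 (S)-γ-dihydroionone, 4-[(1S)-2,2-dimethyl-6-methylidenecyclohexyl]butan-2-one
Conditions: 9-mesityl-3,6-di-tert-butyl-10-phenylacridinium tetrafluoroborate (3 mol %), CrCl2 (10 mol %), 2,2′-(cyclopropane-1,1-diyl)bis(cis-3a,8a-dihydro-8H-indeno[1,2-d]oxazole) (12 mol %, enantiomer chosen for the C1″ configuration of 6), 2,4,6-collidine (20 mol %), MeOH (10 equiv), CH2Cl2, 450 nm LEDs, −20 °C
Reagents that add atoms: none
Why: Proposed new method: the excited acridinium oxidises only the tetrasubstituted alkene (about +1.6 V) to its radical cation, collidine removes an allylic proton, divalent chromium captures the allyl radical, and the trivalent allylchromium settles with the metal on the unhindered ring-methyl carbon; methanol bound to the chiral bis(oxazoline)–chromium centre then protonates the γ-carbon C1″ through a closed six-membered transition state, creating the exocyclic methylidene and the C1″–H stereocentre on one face, and the 1,1-disubstituted product (oxidation potential above +2.2 V) cannot be re-oxidised, so it accumulates against thermodynamics and is not racemised; the closest known reactions are the achiral photoredox/chromium contra-thermodynamic positional alkene isomerisation and the enantioselective γ-addition of catalytically generated chiral allylchromium species to aldehydes, and what is new is a stereocentre-forming enantioselective protodemetalation on a tetrasubstituted cycloalkene.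

Step 4
Reactants: 6 (S)-γ-dihydroionone
Product: 7 trisylhydrazone N′-{4-[(1S)-2,2-dimethyl-6-methylidenecyclohexyl]butan-2-ylidene}-2,4,6-tri(propan-2-yl)benzenesulfonohydrazide (mainly E)
Conditions: 2,4,6-(i-Pr)3C6H2SO2NHNH2 (1.05 equiv), MeOH, rt
Reagents that add atoms: 2,4,6-triisopropylbenzenesulfonyl hydrazide, CC(C)c1cc(C(C)C)c(S(=O)(=O)NN)c(C(C)C)c1
Why: Hydrazone condensation at the unhindered methyl ketone under neutral conditions leaves the acid-labile exocyclic alkene and the non-epimerisable C1″ centre untouched, and the E-hydrazone (sulfonamide syn to the methyl) is the isomer needed for regioselective deprotonation in step 5.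

Step 5
Reactants: 7 trisylhydrazone; 4 six-membered lactol
Product: 10 allylic diol (1R,2R,4aS,8aS)-1-{6-[(1S)-2,2-dimethyl-6-methylidenecyclohexyl]-3-hydroxy-4-methylidenehexyl}-2,5,5,8a-tetramethyldecahydronaphthalen-2-ol (both C3′ epimers), via alkenyllithium 8 (not isolated), via lithium lactolate 9 (not isolated)
Conditions: 7, n-BuLi (2.05 equiv), THF, −78 °C then 0 °C (−N2); separately 4 (1.3 equiv), n-BuLi (1.3 equiv), THF, −78 °C; combine at −78 °C → 0 °C; then H2O
Reagents that add atoms: none
Why: Shapiro reaction: the hydrazone dianion, formed by deprotonation of the methyl group syn to the sulfonamide, loses sulfinate and N2 to give the 1,1-disubstituted alkenyllithium, which adds 1,2 to the aldehyde tautomer of the lactolate (the hemiacetal of a hindered tertiary alkoxide opens readily); the C3′ carbinol centre forms unselectively, which does not matter because it is erased in step 6.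

Step 6
Reactants: 10 allylic diol
Product: 12 target (1R,2R,4aS,8aS)-1-{(3E)-6-[(1S)-2,2-dimethyl-6-methylidenecyclohexyl]-4-(hydroxymethyl)hex-3-en-1-yl}-2,5,5,8a-tetramethyldecahydronaphthalen-2-ol, via trimethylsilyl ether 11 (not isolated)
Conditions: Ph3SiOReO3 (3 mol %), N,O-bis(trimethylsilyl)acetamide (1.3 equiv), Et2O, −50 → −20 °C; then K2CO3, MeOH, rt
Reagents that add atoms: none
Why: Key C–O bond formation by 1,3-transposition of an allylic alcohol under heptavalent rhenium catalysis: the perrhenate ester of the C3′ carbinol undergoes a chair [3,3]-sigmatropic shift with the C2′ chain equatorial, so oxygen is delivered to the methylidene carbon and the new C3′=C4′ bond is E from either C3′ epimer (the same preference as in a Johnson–Claisen rearrangement of such alcohols), while the silylating agent caps only the unhindered primary alcohol as it forms and so blocks the reverse shift and E/Z equilibration; the tertiary C2 hydroxyl is too hindered to react at this temperature.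

**Compound list**

1 | (+)-sclareolide | O=C1C[C@@H]2[C@@]3(C)CCCC(C)(C)[C@@H]3CC[C@@]2(C)O1 | starting material
2 | sclareolide lactol (anomer mixture) | OC1C[C@@H]2[C@@]3(C)CCCC(C)(C)[C@@H]3CC[C@@]2(C)O1 | intermediate
3 | hydroxy enol ether, (1R,2R,4aS,8aS)-1-(3-methoxyprop-2-en-1-yl)-2,5,5,8a-tetramethyldecahydronaphthalen-2-ol (E/Z mixture) | COC=CC[C@@H]1[C@@]2(C)CCCC(C)(C)[C@@H]2CC[C@@]1(C)O | intermediate
4 | six-membered lactol, (4aR,6aS,10aS,10bR)-4a,7,7,10a-tetramethyldodecahydro-1H-benzo[f]chromen-3-ol (anomer mixture) | OC1CC[C@@H]2[C@@]3(C)CCCC(C)(C)[C@@H]3CC[C@@]2(C)O1 | intermediate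
5 | dihydro-β-ionone | CC(=O)CCC1=C(C)CCCC1(C)C | starting material
6 | (S)-γ-dihydroionone | C=C1CCCC(C)(C)[C@@H]1CCC(C)=O | intermediate
7 | trisylhydrazone of 6 | C=C1CCCC(C)(C)[C@@H]1CCC(C)=NNS(=O)(=O)c1c(C(C)C)cc(C(C)C)cc1C(C)C | intermediate
8 | alkenyllithium, {4-[(1S)-2,2-dimethyl-6-methylidenecyclohexyl]but-1-en-2-yl}lithium | C=C1CCCC(C)(C)[C@@H]1CCC(=C)[Li] | intermediate
9 | lithium lactolate of 4 | [Li]OC1CC[C@@H]2[C@@]3(C)CCCC(C)(C)[C@@H]3CC[C@@]2(C)O1 | intermediate
10 | allylic diol (C3′ epimers) | C=C1CCCC(C)(C)[C@@H]1CCC(=C)C(O)CC[C@@H]1[C@@]2(C)CCCC(C)(C)[C@@H]2CC[C@@]1(C)O | intermediate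
11 | trimethylsilyl ether of 12 (primary O–SiMe3, E) | C=C1CCCC(C)(C)[C@@H]1CC/C(=C\CC[C@@H]1[C@@]2(C)CCCC(C)(C)[C@@H]2CC[C@@]1(C)O)CO[Si](C)(C)C | intermediate
12 | target CNP0209309.1 | C=C1CCCC(C)(C)[C@@H]1CC/C(=C\CC[C@@H]1[C@@]2(C)CCCC(C)(C)[C@@H]2CC[C@@]1(C)O)CO | target

**Totals**

Total step count: 6.
Longest linear sequence: 4 steps (5 → 6 → 7 → 10 → 12; the arm 1 → 2 → 4 → 10 → 12 is equally long).

**Steps most likely to fail**

Step 3 (the proposed new step). The enantioselectivity of the protonation is untested. Deprotonation at the ring CH2 or the chain CH2 gives other allylchromium isomers; the trisubstituted alkenes they produce are still oxidisable and are fed back into the cycle, but this may lower the ee. The allylchromium could also add to the ketone instead of being protonated. The fallback uses known chemistry only; it sets out from 5 and comes back at 6. Acetalise 5 with ethane-1,2-diol (TsOH, toluene, water removal) to the dioxolane F1. Epoxidise the tetrasubstituted alkene with mCPBA (NaHCO3, CH2Cl2, 0 °C) to the racemic epoxy ketal F2. Isomerise the epoxide with diethylaluminium 2,2,6,6-tetramethylpiperidide (toluene, 0 °C), which abstracts a hydrogen of the ring methyl, to the racemic tertiary allylic alcohol F3 that already carries the exocyclic methylidene. Acylate its lithium alkoxide (n-BuLi, then ClCO2Me) to the methyl carbonate F4. Reduce F4 with HCO2H and 1,8-bis(dimethylamino)naphthalene under Pd2(dba)3 and (R)-2-(diphenylphosphino)-2′-methoxy-1,1′-binaphthyl (or its enantiomer): the π-allyl complex formed by zerovalent palladium erases the carbinol stereocentre, and the hydride from formate is delivered enantioselectively to the more substituted allyl terminus (asymmetric formate hydrogenolysis, which keeps the alkene exocyclic), giving the (S)-ketal F5. Hydrolyse F5 (pyridinium tosylate, wet acetone) to 6.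

Step 5. The lactolate may open too slowly, and the alkenyllithium may act as a base. The fallback sets out from 4 and comes back at 10. Oxidise 4 (PhI(OAc)2, catalytic TEMPO, CH2Cl2) to the δ-lactone F6. Add alkenyllithium 8, made as in step 5, at −78 °C; the lithium hemiketal survives until work-up and gives the hydroxy enone F7. Reduce F7 1,2 under Luche conditions (NaBH4, CeCl3·7H2O, MeOH, −40 °C) to 10. This replaces addition to a latent aldehyde by acyl substitution followed by reduction.

Step 6. The silylating agent may cap the secondary alcohol of 10 before it rearranges (that material is recovered as 10). The tertiary alcohol may ionise, or the allyl cation may be trapped by it as a cyclic ether. The E/Z ratio may erode if trapping is slow. The fallback sets out from 10 and comes back at 12. PhSSPh and PBu3 (THF, rt) convert the secondary allylic alcohol by SN2 into the phenyl sulfide F8, the tertiary alcohol staying inert. mCPBA (1.0 equiv, CH2Cl2, −78 °C) gives the sulfoxide F9. Warming F9 with Et2NH in MeOH brings about the Mislow–Evans [2,3] sulfoxide–sulfenate rearrangement, and irreversible cleavage of the sulfenate gives 12 with E geometry. Any primary sulfide from SN2′ attack in the first operation returns 10 after the same oxidation and rearrangement and is recycled.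

**Further compounds**

F1 | step 3 | 2-methyl-2-[2-(2,6,6-trimethylcyclohex-1-en-1-yl)ethyl]-1,3-dioxolane | CC1(CCC2=C(C)CCCC2(C)C)OCCO1
F2 | step 3 | racemic 2-methyl-2-[2-(2,2,6-trimethyl-7-oxabicyclo[4.1.0]heptan-1-yl)ethyl]-1,3-dioxolane | CC1(CCC23OC2(C)CCCC3(C)C)OCCO1
F3 | step 3 | racemic 2,2-dimethyl-6-methylidene-1-[2-(2-methyl-1,3-dioxolan-2-yl)ethyl]cyclohexan-1-ol | CC1(CCC2(O)C(=C)CCCC2(C)C)OCCO1
F4 | step 3 | racemic methyl carbonate of F3 | CC1(CCC2(OC(=O)OC)C(=C)CCCC2(C)C)OCCO1
F5 | step 3 | 2-{2-[(1S)-2,2-dimethyl-6-methylidenecyclohexyl]ethyl}-2-methyl-1,3-dioxolane | C=C1CCCC(C)(C)[C@@H]1CCC1(C)OCCO1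
F6 | step 5 | δ-lactone (4aR,6aS,10aS,10bR)-4a,7,7,10a-tetramethyldodecahydro-3H-benzo[f]chromen-3-one | O=C1CC[C@@H]2[C@@]3(C)CCCC(C)(C)[C@@H]3CC[C@@]2(C)O1
F7 | step 5 | hydroxy enone, 6-[(1S)-2,2-dimethyl-6-methylidenecyclohexyl]-1-[(1R,2R,4aS,8aS)-2-hydroxy-2,5,5,8a-tetramethyldecahydronaphthalen-1-yl]-4-methylidenehexan-3-one | C=C1CCCC(C)(C)[C@@H]1CCC(=C)C(=O)CC[C@@H]1[C@@]2(C)CCCC(C)(C)[C@@H]2CC[C@@]1(C)O
F8 | step 6 | C3′ phenyl sulfide of 10 (C3′ epimers) | C=C1CCCC(C)(C)[C@@H]1CCC(=C)C(Sc1ccccc1)CC[C@@H]1[C@@]2(C)CCCC(C)(C)[C@@H]2CC[C@@]1(C)O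
F9 | step 6 | C3′ phenyl sulfoxide of 10 (diastereomer mixture) | C=C1CCCC(C)(C)[C@@H]1CCC(=C)C(S(=O)c1ccccc1)CC[C@@H]1[C@@]2(C)CCCC(C)(C)[C@@H]2CC[C@@]1(C)O
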